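## Structural features

The target is a flavan: an aromatic ring A fused to the dihydropyran ring C (chroman numbering O1, C2–C4, C4a, C5–C8, C8a), with a 2,4-dihydroxyphenyl ring B on C2. C2 is the only stereocentre; it is S, benzylic to ring B and bonded to O1, and has no neighbouring stereocentre to relay or report its configuration. Ring A is a contiguously tetrasubstituted benzene: C4a carries the C4 methylene, C8a carries O1, C8 carries the (E)-4-hydroxy-3-methylbut-2-enyl chain and C7 carries the methoxy group. The fragile points are three. The C2–O1 ether can ionise under acid because ring B is ortho/para-dioxygenated, and can open under base once the phenols are free. The E-trisubstituted allylic alcohol rules out hydrogenation, hydrogenolysis and strong acid. The resorcinol ring is sensitive to oxidants. The real difficulty is the regiochemistry of the crowded oxygen–carbon–oxygen array C8a/C8/C7 together with absolute control at an isolated, easily ionised benzylic ether carbon. The feature used here is that C8a and C7, the two oxygen-bearing carbons flanking the alkylated C8, are the carbonyl carbons of a 2-alkylcyclohexane-1,3-dione. In that oxidation state C8a is an electrophilic carbon that can accept the C2 oxygen and C4a is an enolisable carbon that can carry C4 as an acyl carbon. C2–C3 and O1–C8a can therefore be made on a non-aromatic ring A, and the C4 oxygen is later spent on aromatisation.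

## Logic of the disconnections

16 to 15: three O–Si bonds are cut. The two phenols and the allylic alcohol must be masked through enolate, Lewis acid and hydride chemistry, and fluoride-labile groups let all three fall in one step without acid or hydrogen. The forward step must keep the freed phenols from reaching strongly basic conditions.

15 to 13 (through 14): no skeletal bond is cut. Ring A is taken back to a cyclohexadiene with a carbonyl at C4, so the C4 methylene becomes C=O and C5/C6 become CH2. This turns the 1,2,3-substituted arene into a vinylogous ester whose substitution pattern comes from a symmetric dione. The demand is that the forward step ionises the C4–O bond of 14 and moves protons around ring A without ionising C2–O1 and without water that could hydrolyse the C7 enol ether.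

13 to 9 and 11 (through 12): C2–C3 and O1–C8a are cut. C2 is a carbinol carbon beta to the C4 carbonyl (aldol retron) and O1–C8a is the enol ether of a 1,3-dicarbonyl unit (condensation retron). Ring C and the only stereocentre disappear together and two fragments of similar size result. The forward step must choose the aldehyde face by catalyst control alone, react only at the terminal diene carbon, and close the ring without breaking the C2–O bond. A check of the atom mapping of 9, 11 and 13 against 16 found them consistent (2S in 13 and in 16) and needing no correction.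

9 to 7 (through 8): two O–Si bonds are cut. The forward step must place the second enolisation at the acetyl methyl and not at the C6 methylene of chroman numbering. As a design improvement the allylic oxygen carries a tert-butyldiphenylsilyl group from the start, so that it outlasts the acid treatments after the aldol; the phenols keep tert-butyldimethylsilyl groups.

7 to 6: the C4–C4a bond is cut (acetyl carbon to the alpha-prime carbon of the enone). That carbon is the kinetic enolate position of a vinylogous ester, so the bond maps onto an enolate acylation. The demand is C- over O-acylation.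

6 to 5: the O–CH3 bond is cut. Because 5 is symmetric only one enol ether can form. The demand is O- over C-methylation.

5 to 3 and 4: the bond from C8 to the allylic CH2 is cut. C8 is the doubly activated carbon of 4 and the side chain arrives as an allylic electrophile, so all six ring A carbons come from 4. The demand is single C-allylation at the unsubstituted allyl terminus with the E geometry kept.

3 to 2 to 1: the O–Si bond, then the allylic C–O bond of 2, which goes back to a C–H bond of the E-methyl group of 1. The demand is E-selective allylic oxidation.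

11 to 10: two O–Si bonds are cut; the silyl ethers remove the acidic protons before the Lewis acid step.

## Other disconnections considered

Alternative 1: Ring A is cut at C8a–C8, C6–C7 and C4a–C8a, giving diazo enone A2 and ynol ether A3. In the forward step light converts A2 by Wolff rearrangement into a vinylketene, which adds A3 in a [2+2] sense. Four-electron opening of the cyclobutenone and six-electron closure then give phenol A1, with the C8a hydroxyl from the ketene carbon and the C7 methoxy and C8 chain from the alkyne.
- In favour: the ketene/ynol ether polarity fixes the oxygen–carbon–oxygen pattern, which equals the chosen plan on ring A regiocontrol. Ring A is aromatic as soon as it exists, so no dehydrative aromatisation is run next to the C2 ether; on that point it is better. The carbinol centre is set beforehand by a ketone reduction.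
- Against: A3 is a skipped enyne ynol ether, sensitive to acid and to base-induced isomerisation. The key step needs diazo chemistry and photolysis, builds no stereocentre and leaves ring C open. A1 still needs selective removal of its triethylsilyl group, a Mitsunobu closure that must invert cleanly at a carbon bearing an ortho/para-dioxygenated aryl group (prone to ionisation and loss of configuration), and desilylation.
- Comparison: both plans organise ring A around the same triad. Mechanistically this is a pericyclic cascade without catalyst control against a catalyst-controlled polar aldol. Two multistep fragments plus about four steps after the key step make it clearly longer than the ten steps below.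

Alternative 2: The cut is C2–C3 together with the C4–H bond, giving benzylidene malonate A5. In the forward step a chiral Lewis acid bound to the malonate triggers a 1,5-hydride shift from the benzylic O–CH2 to C4, and the malonate carbon adds to the resulting oxocarbenium ion to give chroman diester A4. The descriptor of A4 is 2R although its spatial arrangement at C2 is that of 16, because the quaternary C3 outranks the aryl group.
- In favour: ring A is aromatic throughout, so no dearomatised intermediate or dienyl cation sits near C2; on that point it is better. The electron-rich benzyl group is a good hydride donor, so the substrate suits the mechanism. The same C2–C3 bond is formed as in the chosen plan, so the two are equal there.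
- Against: the geminal diester must be removed by deallylation, one thermal decarboxylation and one radical decarboxylation, three or more steps against two after the chosen key step. Enantioselective hydride-shift cyclisations are better established for amine donors than for aryl benzyl ethers. The O-aryl oxocarbenium ion can re-form under the same Lewis acid and erode C2. A5 needs a 2-hydroxy-3-alkyl-4-methoxybenzaldehyde, so the 1,2,3-pattern must still be solved on an arene.
- Comparison: equal on the bond formed and on redox economy in the key step; worse on step economy after it and on precedent for absolute control.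

Alternative 3: The cuts are O1–C2 and C3–C4, giving salicyl alcohol A7 and styrene A8. In the forward step A7 loses water to an ortho-quinone methide, which adds A8 in an inverse-demand [4+2] cycloaddition to give A6, the tris(tert-butyldimethylsilyl) ether of 16.
- In favour: it is the most convergent plan and A6 is one desilylation from the target, so its step economy is better than the chosen plan. The regiochemistry is polarity-matched and equal to the chosen plan.
- Against: the quinone methide from A7 has no substituent on its methide carbon and no handle for a catalyst, and catalyst-controlled face selection between such a short-lived heterodiene and a simple styrene has no general solution. Quinone methide oligomerisation and cationic polymerisation of A8 compete. A7 also requires the 1,2,3-pattern to be built on an arene.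
- Comparison: structurally it forms the two ring C bonds that the chosen plan does not; mechanistically the stereocentre would be set by a catalyst not bound to either partner, against an aldehyde held on titanium in the chosen plan. It is shorter, but a single enantiomer would most likely need a resolution, and that decides against it.

Key step: step 8

Assumption: (S)-BINOL is taken to direct the diene to the Si face of 11, by analogy with titanium–BINOL additions to aryl aldehydes; if the first sample of 13 shows the opposite sense, (R)-BINOL is used and nothing else changes.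

## Route

Step 1
Reactants: 1 prenyl acetate (3-methylbut-2-en-1-yl acetate)
Product: 2 (E)-4-hydroxy-3-methylbut-2-en-1-yl acetate
Conditions: SeO2 (0.3 equiv), t-BuOOH (2.5 equiv), CH2Cl2, rt
Reagents that add atoms: selenium dioxide, O=[Se]=O (delivers the oxygen); tert-butyl hydroperoxide, CC(C)(C)OO (re-oxidises selenium and is the net oxygen source)
Why: Selenium dioxide allylic oxidation (ene reaction, then [2,3]-sigmatropic shift) attacks the methyl group trans to the chain at the more substituted alkene carbon and should give the E allylic alcohol; the acetate is inert.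

Step 2
Reactants: 2 (E)-4-hydroxy-3-methylbut-2-en-1-yl acetate
Product: 3 (E)-4-(tert-butyldiphenylsilyloxy)-3-methylbut-2-en-1-yl acetate
Conditions: TBDPSCl, imidazole, DMF, 0 °C to rt
Reagents that add atoms: tert-butylchlorodiphenylsilane, CC(C)(C)[Si](Cl)(c1ccccc1)c1ccccc1
Why: Standard imidazole-promoted silylation of a primary alcohol; the bulky, acid-stable silyl ether is chosen to survive the later TFA and pyridinium tosylate treatments.

Step 3
Reactants: 3 (E)-4-(tert-butyldiphenylsilyloxy)-3-methylbut-2-en-1-yl acetate; 4 cyclohexane-1,3-dione (2 equiv)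
Product: 5 2-[(E)-4-(tert-butyldiphenylsilyloxy)-3-methylbut-2-enyl]cyclohexane-1,3-dione
Conditions: Pd(PPh3)4 (5 mol %), Et3N (2 equiv), THF, 50 °C
Reagents that add atoms: none
Why: Tsuji–Trost allylation: zerovalent palladium ionises the allylic acetate and the soft dione enolate attacks the unsubstituted allyl terminus, giving the linear E product; O-allylation is reversible under palladium so the C-allyl dione should accumulate, and excess 4 limits double allylation.

Step 4
Reactants: 5 2-[(E)-4-(tert-butyldiphenylsilyloxy)-3-methylbut-2-enyl]cyclohexane-1,3-dione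
Product: 6 3-methoxy-2-[(E)-4-(tert-butyldiphenylsilyloxy)-3-methylbut-2-enyl]cyclohex-2-en-1-one
Conditions: Me2SO4, K2CO3, acetone, reflux
Reagents that add atoms: dimethyl sulfate, COS(=O)(=O)OC
Why: O-alkylation of the ambident dione enolate by a hard methylating agent; C2 is already substituted and hindered, and the symmetry of 5 allows only one enol ether.

Step 5
Reactants: 6 3-methoxy-2-[(E)-4-(tert-butyldiphenylsilyloxy)-3-methylbut-2-enyl]cyclohex-2-en-1-one
Product: 7 6-acetyl-3-methoxy-2-[(E)-4-(tert-butyldiphenylsilyloxy)-3-methylbut-2-enyl]cyclohex-2-en-1-one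
Conditions: LiN(iPr)2 (2.1 equiv), THF, −78 °C; 1-acetylbenzotriazole, −78 to −20 °C; aq. NH4Cl
Reagents that add atoms: 1-acetylbenzotriazole, CC(=O)n1nnc2ccccc12
Why: Kinetic deprotonation of a vinylogous ester occurs at the alpha-prime carbon (C6), and N-acylbenzotriazoles acylate lithium enolates on carbon (Claisen-type acylation); the second equivalent of base takes up the acidic proton of the new beta-diketone, whose C6 centre is stereochemically irrelevant.

Step 6
Reactants: 7 6-acetyl-3-methoxy-2-[(E)-4-(tert-butyldiphenylsilyloxy)-3-methylbut-2-enyl]cyclohex-2-en-1-one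
Product: 9 4-methoxy-3-[(E)-4-(tert-butyldiphenylsilyloxy)-3-methylbut-2-enyl]-2-(trimethylsilyloxy)-1-[1-(trimethylsilyloxy)ethenyl]cyclohexa-1,3-diene, via mono(trimethylsilyl) enol ether 8 (not isolated)
Conditions: TMSCl, Et3N, toluene, rt; filter, concentrate; LiN(iPr)2, THF, −78 °C, then TMSCl, −78 to 0 °C
Reagents that add atoms: chlorotrimethylsilane, C[Si](C)(C)Cl
Why: Two-stage preparation of a 1,3-bis(silyloxy)diene from a beta-diketone: the enol is O-silylated, then kinetic deprotonation alpha to the remaining carbonyl (the acetyl methyl, favoured over the remote vinylogous methylene) and O-silylation give the diene, which is used at once because it is moisture-sensitive.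

Step 7
Reactants: 10 2,4-dihydroxybenzaldehyde
Product: 11 2,4-bis(tert-butyldimethylsilyloxy)benzaldehyde
Conditions: TBSCl (2.4 equiv), imidazole, DMF, rt
Reagents that add atoms: tert-butylchlorodimethylsilane, CC(C)(C)[Si](C)(C)Cl
Why: Imidazole-promoted silylation of both phenols; the hydrogen-bonded ortho phenol reacts more slowly, hence the excess reagent.

Step 8
Reactants: 9 4-methoxy-3-[(E)-4-(tert-butyldiphenylsilyloxy)-3-methylbut-2-enyl]-2-(trimethylsilyloxy)-1-[1-(trimethylsilyloxy)ethenyl]cyclohexa-1,3-diene (1.5 equiv); 11 2,4-bis(tert-butyldimethylsilyloxy)benzaldehyde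
Product: 13 (2S)-2-[2,4-bis(tert-butyldimethylsilyloxy)phenyl]-8-[(E)-4-(tert-butyldiphenylsilyloxy)-3-methylbut-2-enyl]-7-methoxy-2,3,5,6-tetrahydro-4H-chromen-4-one, via silylated aldol adduct 12 (not isolated)
Conditions: (S)-BINOL (20 mol %), Ti(OiPr)4 (20 mol %), 4 Å MS, THF, −78 to −20 °C; then TFA, CH2Cl2, −20 to 0 °C; aq. NaHCO3
Reagents that add atoms: none
Why: The BINOL titanate formed from Ti(OiPr)4 binds the aldehyde oxygen of 11, and the unsubstituted terminal carbon of the bis(silyloxy)diene unit of 9 adds through an open transition state, making C2–C3 and passing a trimethylsilyl group to the new oxygen to give 12. The closest known reaction type is the titanium–BINOL-catalysed vinylogous Mukaiyama aldol of 1,3-bis(silyloxy)dienes with aryl aldehydes completed by acid cyclodehydration to a 2,3-dihydro-4H-pyran-4-one, in effect a stepwise hetero-Diels–Alder reaction. TFA then removes both trimethylsilyl groups, the C2 hydroxyl adds to the C8a carbonyl in a 6-exo-trig hemiketalisation and water is lost toward C4a, so ring C closes through O1–C8a as a vinylogous ester. The C2 stereocentre is set by the catalyst alone: the (S)-BINOL ligand shields one face of the bound aldehyde so that Si-face attack gives 2S, and because the C2–O bond is not broken in the ring closure or later, this configuration is carried to 16. Regioselectivity on the nucleophile is secured by the substrate: the internal diene carbon C4a is fully substituted and the enol ether carbon C8 is tetrasubstituted, leaving the terminal CH2 as the only accessible nucleophilic site. In the ring closure only C8a lies within six-membered reach of the hydroxyl, since attack at C7 would need an eight-membered ring. The step needs the catalysed pathway to outrun any silyl-mediated racemic background, hence the low temperature and molecular sieves, and it needs a short, cold acid treatment so that the electron-rich benzylic C2–O bond and the aryl silyl ethers survive.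

Step 9
Reactants: 13 (2S)-2-[2,4-bis(tert-butyldimethylsilyloxy)phenyl]-8-[(E)-4-(tert-butyldiphenylsilyloxy)-3-methylbut-2-enyl]-7-methoxy-2,3,5,6-tetrahydro-4H-chromen-4-one
Product: 15 (2S)-2-[2,4-bis(tert-butyldimethylsilyloxy)phenyl]-8-[(E)-4-(tert-butyldiphenylsilyloxy)-3-methylbut-2-enyl]-7-methoxychroman, via dienyl carbinol 14 (not isolated)
Conditions: iBu2AlH (1.3 equiv), CH2Cl2, −78 °C; aq. potassium sodium tartrate; crude 14: PPTS (0.2 equiv), 4 Å MS, CH2Cl2, 0 °C to rt
Reagents that add atoms: none
Why: 1,2-Hydride addition to the vinylogous ester carbonyl (as in a Stork–Danheiser sequence) gives 14, whose C4–O bond ionises under weak anhydrous acid to a dienyl cation stabilised by O1 and the methoxy group. Loss of a proton gives a cross-conjugated triene that should tautomerise to the anisole under the same acid, driven by aromatisation, with C4 left as CH2 and C2–O1 untouched.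

Step 10
Reactants: 15 (2S)-2-[2,4-bis(tert-butyldimethylsilyloxy)phenyl]-8-[(E)-4-(tert-butyldiphenylsilyloxy)-3-methylbut-2-enyl]-7-methoxychroman
Product: 16 morusyunnansin E, 4-{(2S)-8-[(E)-4-hydroxy-3-methylbut-2-enyl]-7-methoxychroman-2-yl}benzene-1,3-diol
Conditions: Bu4NF (5 equiv), AcOH (5 equiv), THF, 0 °C to rt
Reagents that add atoms: none
Why: Fluoride cleaves the two aryl and the primary silyl ethers; the acetic acid buffer keeps the phenols protonated so that base-induced opening at C2 through a quinone methide is avoided and the 2S centre is retained.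

## Compound list

1 | prenyl acetate (3-methylbut-2-en-1-yl acetate) | CC(C)=CCOC(C)=O | starting material
2 | (E)-4-hydroxy-3-methylbut-2-en-1-yl acetate | CC(=O)OC/C=C(\C)CO | intermediate
3 | (E)-4-(tert-butyldiphenylsilyloxy)-3-methylbut-2-en-1-yl acetate | CC(=O)OC/C=C(\C)CO[Si](c1ccccc1)(c1ccccc1)C(C)(C)C | intermediate
4 | cyclohexane-1,3-dione | O=C1CCCC(=O)C1 | starting material
5 | 2-[(E)-4-(tert-butyldiphenylsilyloxy)-3-methylbut-2-enyl]cyclohexane-1,3-dione | O=C1CCCC(=O)C1C/C=C(\C)CO[Si](c1ccccc1)(c1ccccc1)C(C)(C)C | intermediate
6 | 3-methoxy-2-[(E)-4-(tert-butyldiphenylsilyloxy)-3-methylbut-2-enyl]cyclohex-2-en-1-one | COC1=C(C/C=C(\C)CO[Si](c2ccccc2)(c2ccccc2)C(C)(C)C)C(=O)CCC1 | intermediate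
7 | 6-acetyl-3-methoxy-2-[(E)-4-(tert-butyldiphenylsilyloxy)-3-methylbut-2-enyl]cyclohex-2-en-1-one (drawn as diketone; C6 unspecified, largely enolised) | CC(=O)C1CCC(OC)=C(C/C=C(\C)CO[Si](c2ccccc2)(c2ccccc2)C(C)(C)C)C1=O | intermediate
8 | 1-{4-methoxy-3-[(E)-4-(tert-butyldiphenylsilyloxy)-3-methylbut-2-enyl]-2-(trimethylsilyloxy)cyclohexa-1,3-dien-1-yl}ethanone (mono(trimethylsilyl) enol ether of 7; its O-to-O silyl-shift isomer is equivalent) | CC(=O)C1=C(O[Si](C)(C)C)C(C/C=C(\C)CO[Si](c2ccccc2)(c2ccccc2)C(C)(C)C)=C(OC)CC1 | intermediate
9 | 4-methoxy-3-[(E)-4-(tert-butyldiphenylsilyloxy)-3-methylbut-2-enyl]-2-(trimethylsilyloxy)-1-[1-(trimethylsilyloxy)ethenyl]cyclohexa-1,3-diene (bis(trimethylsilyl) dienol ether of 7) | C=C(O[Si](C)(C)C)C1=C(O[Si](C)(C)C)C(C/C=C(\C)CO[Si](c2ccccc2)(c2ccccc2)C(C)(C)C)=C(OC)CC1 | intermediate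
10 | 2,4-dihydroxybenzaldehyde | O=Cc1ccc(O)cc1O | starting material
11 | 2,4-bis(tert-butyldimethylsilyloxy)benzaldehyde | O=Cc1ccc(O[Si](C)(C)C(C)(C)C)cc1O[Si](C)(C)C(C)(C)C | intermediate
12 | (3S)-3-[2,4-bis(tert-butyldimethylsilyloxy)phenyl]-1-{4-methoxy-3-[(E)-4-(tert-butyldiphenylsilyloxy)-3-methylbut-2-enyl]-2-(trimethylsilyloxy)cyclohexa-1,3-dien-1-yl}-3-(trimethylsilyloxy)propan-1-one | COC1=C(C/C=C(\C)CO[Si](c2ccccc2)(c2ccccc2)C(C)(C)C)C(O[Si](C)(C)C)=C(CC1)C(=O)C[C@H](O[Si](C)(C)C)c1ccc(O[Si](C)(C)C(C)(C)C)cc1O[Si](C)(C)C(C)(C)C | intermediate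
13 | (2S)-2-[2,4-bis(tert-butyldimethylsilyloxy)phenyl]-8-[(E)-4-(tert-butyldiphenylsilyloxy)-3-methylbut-2-enyl]-7-methoxy-2,3,5,6-tetrahydro-4H-chromen-4-one | COC1=C(C/C=C(\C)CO[Si](c3ccccc3)(c3ccccc3)C(C)(C)C)C2=C(CC1)C(=O)C[C@@H](c1ccc(O[Si](C)(C)C(C)(C)C)cc1O[Si](C)(C)C(C)(C)C)O2 | intermediate
14 | (2S)-2-[2,4-bis(tert-butyldimethylsilyloxy)phenyl]-8-[(E)-4-(tert-butyldiphenylsilyloxy)-3-methylbut-2-enyl]-7-methoxy-2,3,5,6-tetrahydro-4H-chromen-4-ol (both C4 epimers) | COC1=C(C/C=C(\C)CO[Si](c3ccccc3)(c3ccccc3)C(C)(C)C)C2=C(CC1)C(O)C[C@@H](c1ccc(O[Si](C)(C)C(C)(C)C)cc1O[Si](C)(C)C(C)(C)C)O2 | intermediate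
15 | (2S)-2-[2,4-bis(tert-butyldimethylsilyloxy)phenyl]-8-[(E)-4-(tert-butyldiphenylsilyloxy)-3-methylbut-2-enyl]-7-methoxychroman | COc1ccc2c(c1C/C=C(\C)CO[Si](c3ccccc3)(c3ccccc3)C(C)(C)C)O[C@H](c1ccc(O[Si](C)(C)C(C)(C)C)cc1O[Si](C)(C)C(C)(C)C)CC2 | intermediate
16 | morusyunnansin E, 4-{(2S)-8-[(E)-4-hydroxy-3-methylbut-2-enyl]-7-methoxychroman-2-yl}benzene-1,3-diol | COc1ccc2c(c1C/C=C(\C)CO)O[C@H](c1ccc(O)cc1O)CC2 | target

## Step count and least certain steps

Total: 10 steps. Longest linear sequence: 9 steps (steps 1–6 and 8–10); step 7 is the one-step side branch.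

**Step 8 (key step).** The aldehyde is electron-rich and ortho-substituted, so slow turnover of the titanium catalyst and poor facial selectivity are the most likely failures. A racemic silyl-mediated background could add to this, and during the TFA stage loss of water from the aldol or ionisation at the benzylic carbon could lower yield and enantiopurity.

Fallback: the stereocentre is set on the aldehyde by a reagent-controlled Brown allylation and the C4–C4a bond is made by an aldol. The sequence sets out from 11 and 6 and returns at 13.
- 11 is allylated with the Ipc2B(allyl) reagent derived from (+)-α-pinene (Et2O, −78 °C, ethanolamine work-up) to give (S)-1-[2,4-bis(tert-butyldimethylsilyloxy)phenyl]but-3-en-1-ol F1.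
- Silylation (Et3SiCl, imidazole) gives (S)-triethylsilyl ether F2.
- Lemieux–Johnson cleavage (OsO4 cat., NaIO4, 2,6-lutidine, dioxane–water) gives (S)-3-[2,4-bis(tert-butyldimethylsilyloxy)phenyl]-3-(triethylsilyloxy)propanal F3.
- The lithium enolate of 6 (LiN(iPr)2, THF, −78 °C) adds to F3 to give beta-hydroxy ketone F4 as a diastereomer mixture.
- Dess–Martin oxidation gives beta-diketone F5.
- TFA in CH2Cl2 removes the triethylsilyl group and cyclodehydrates F5 to 13.

**Step 9.** The proton shift that completes aromatisation may stall at the triene stage under the weak acid, while a stronger acid raises the risk of ionisation of the C2–O1 bond in the cationic intermediate and loss of configuration. Traces of water could also hydrolyse the C7 enol ether.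

Fallback: ring A is aromatised by oxidation and C4 is deoxygenated under neutral radical conditions (Barton–McCombie). The sequence sets out from 13 and returns at 15.
- DDQ (benzene, rt) dehydrogenates C5–C6 to give (2S)-2-[2,4-bis(tert-butyldimethylsilyloxy)phenyl]-8-[(E)-4-(tert-butyldiphenylsilyloxy)-3-methylbut-2-enyl]-7-methoxychroman-4-one F6.
- NaBH4 (MeOH–THF, 0 °C) gives the chroman-4-ol F7.
- 1,1'-Thiocarbonyldiimidazole gives the O-(chroman-4-yl) imidazole-1-carbothioate F8.
- Bu3SnH with AIBN in toluene at 80 °C removes the C4 oxygen and gives 15.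

**Step 5.** O-acylation of the enolate, or proton transfer from the forming beta-diketone to unreacted enolate, could stop the reaction short.

Fallback: the acetyl group is built by aldol and oxidation. The sequence sets out from 6 and returns at 7. The lithium enolate of 6 adds to acetaldehyde at −78 °C to give 6-(1-hydroxyethyl)-3-methoxy-2-[(E)-4-(tert-butyldiphenylsilyloxy)-3-methylbut-2-enyl]cyclohex-2-en-1-one F9, and Dess–Martin oxidation gives 7.

**Step 3.** Double allylation of 4, attack at the substituted allyl terminus, or E/Z leakage through the allylpalladium intermediate could lower the yield or geometric purity.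

Fallback: classical C-alkylation with an allylic bromide of fixed geometry. The sequence sets out from 3 and returns at 5. Methanolysis (K2CO3, MeOH) gives (E)-4-(tert-butyldiphenylsilyloxy)-3-methylbut-2-en-1-ol F10, Appel bromination (CBr4, PPh3, CH2Cl2, 0 °C) gives (E)-(4-bromo-2-methylbut-2-enyloxy)(tert-butyl)diphenylsilane F11, and alkylation of 4 with F11 (aq. KOH, 1,4-dioxane, rt) gives 5.

## Further compounds

F1 | step 8 | (S)-1-[2,4-bis(tert-butyldimethylsilyloxy)phenyl]but-3-en-1-ol | C=CC[C@H](O)c1ccc(O[Si](C)(C)C(C)(C)C)cc1O[Si](C)(C)C(C)(C)C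
F2 | step 8 | (S)-{1-[2,4-bis(tert-butyldimethylsilyloxy)phenyl]but-3-enyloxy}triethylsilane | C=CC[C@H](O[Si](CC)(CC)CC)c1ccc(O[Si](C)(C)C(C)(C)C)cc1O[Si](C)(C)C(C)(C)C
F3 | step 8 | (S)-3-[2,4-bis(tert-butyldimethylsilyloxy)phenyl]-3-(triethylsilyloxy)propanal | O=CC[C@H](O[Si](CC)(CC)CC)c1ccc(O[Si](C)(C)C(C)(C)C)cc1O[Si](C)(C)C(C)(C)C
F4 | step 8 | 6-{(3S)-3-[2,4-bis(tert-butyldimethylsilyloxy)phenyl]-1-hydroxy-3-(triethylsilyloxy)propyl}-3-methoxy-2-[(E)-4-(tert-butyldiphenylsilyloxy)-3-methylbut-2-enyl]cyclohex-2-en-1-one (diastereomer mixture) | COC1=C(C/C=C(\C)CO[Si](c2ccccc2)(c2ccccc2)C(C)(C)C)C(=O)C(CC1)C(O)C[C@H](O[Si](CC)(CC)CC)c1ccc(O[Si](C)(C)C(C)(C)C)cc1O[Si](C)(C)C(C)(C)C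
F5 | step 8 | 6-{(3S)-3-[2,4-bis(tert-butyldimethylsilyloxy)phenyl]-3-(triethylsilyloxy)propanoyl}-3-methoxy-2-[(E)-4-(tert-butyldiphenylsilyloxy)-3-methylbut-2-enyl]cyclohex-2-en-1-one | COC1=C(C/C=C(\C)CO[Si](c2ccccc2)(c2ccccc2)C(C)(C)C)C(=O)C(CC1)C(=O)C[C@H](O[Si](CC)(CC)CC)c1ccc(O[Si](C)(C)C(C)(C)C)cc1O[Si](C)(C)C(C)(C)C
F6 | step 9 | (2S)-2-[2,4-bis(tert-butyldimethylsilyloxy)phenyl]-8-[(E)-4-(tert-butyldiphenylsilyloxy)-3-methylbut-2-enyl]-7-methoxychroman-4-one | COc1ccc2c(c1C/C=C(\C)CO[Si](c3ccccc3)(c3ccccc3)C(C)(C)C)O[C@H](c1ccc(O[Si](C)(C)C(C)(C)C)cc1O[Si](C)(C)C(C)(C)C)CC2=O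
F7 | step 9 | (2S)-2-[2,4-bis(tert-butyldimethylsilyloxy)phenyl]-8-[(E)-4-(tert-butyldiphenylsilyloxy)-3-methylbut-2-enyl]-7-methoxychroman-4-ol (both C4 epimers) | COc1ccc2c(c1C/C=C(\C)CO[Si](c3ccccc3)(c3ccccc3)C(C)(C)C)O[C@H](c1ccc(O[Si](C)(C)C(C)(C)C)cc1O[Si](C)(C)C(C)(C)C)CC2O
F8 | step 9 | O-{(2S)-2-[2,4-bis(tert-butyldimethylsilyloxy)phenyl]-8-[(E)-4-(tert-butyldiphenylsilyloxy)-3-methylbut-2-enyl]-7-methoxychroman-4-yl} 1H-imidazole-1-carbothioate (both C4 epimers) | COc1ccc2c(c1C/C=C(\C)CO[Si](c3ccccc3)(c3ccccc3)C(C)(C)C)O[C@H](c1ccc(O[Si](C)(C)C(C)(C)C)cc1O[Si](C)(C)C(C)(C)C)CC2OC(=S)n1ccnc1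
F9 | step 5 | 6-(1-hydroxyethyl)-3-methoxy-2-[(E)-4-(tert-butyldiphenylsilyloxy)-3-methylbut-2-enyl]cyclohex-2-en-1-one (diastereomer mixture) | CC(O)C1CCC(OC)=C(C/C=C(\C)CO[Si](c2ccccc2)(c2ccccc2)C(C)(C)C)C1=O
F10 | step 3 | (E)-4-(tert-butyldiphenylsilyloxy)-3-methylbut-2-en-1-ol | OC/C=C(\C)CO[Si](c1ccccc1)(c1ccccc1)C(C)(C)C
F11 | step 3 | (E)-(4-bromo-2-methylbut-2-enyloxy)(tert-butyl)diphenylsilane | BrC/C=C(\C)CO[Si](c1ccccc1)(c1ccccc1)C(C)(C)C
A1 | alternative 1 | 6-{(3R)-3-[2,4-bis(tert-butyldimethylsilyloxy)phenyl]-3-(triethylsilyloxy)propyl}-2-[(E)-4-(tert-butyldimethylsilyloxy)-3-methylbut-2-enyl]-3-methoxyphenol | COc1ccc(CC[C@@H](O[Si](CC)(CC)CC)c2ccc(O[Si](C)(C)C(C)(C)C)cc2O[Si](C)(C)C(C)(C)C)c(O)c1C/C=C(\C)CO[Si](C)(C)C(C)(C)C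
A2 | alternative 1 | (3E,7R)-7-[2,4-bis(tert-butyldimethylsilyloxy)phenyl]-1-diazo-7-(triethylsilyloxy)hept-3-en-2-one | [N-]=[N+]=CC(=O)/C=C/CC[C@@H](O[Si](CC)(CC)CC)c1ccc(O[Si](C)(C)C(C)(C)C)cc1O[Si](C)(C)C(C)(C)C
A3 | alternative 1 | (E)-tert-butyl[(6-methoxy-2-methylhex-2-en-5-yn-1-yl)oxy]dimethylsilane | COC#CC/C=C(\C)CO[Si](C)(C)C(C)(C)C
A4 | alternative 2 | diallyl (2R)-2-[2,4-bis(tert-butyldimethylsilyloxy)phenyl]-8-[(E)-4-(tert-butyldimethylsilyloxy)-3-methylbut-2-enyl]-7-methoxychroman-3,3-dicarboxylate | COc1ccc2c(c1C/C=C(\C)CO[Si](C)(C)C(C)(C)C)O[C@H](c1ccc(O[Si](C)(C)C(C)(C)C)cc1O[Si](C)(C)C(C)(C)C)C(C(=O)OCC=C)(C(=O)OCC=C)C2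
A5 | alternative 2 | diallyl 2-{2-[2,4-bis(tert-butyldimethylsilyloxy)benzyloxy]-3-[(E)-4-(tert-butyldimethylsilyloxy)-3-methylbut-2-enyl]-4-methoxybenzylidene}malonate | COc1ccc(C=C(C(=O)OCC=C)C(=O)OCC=C)c(OCc2ccc(O[Si](C)(C)C(C)(C)C)cc2O[Si](C)(C)C(C)(C)C)c1C/C=C(\C)CO[Si](C)(C)C(C)(C)C
A6 | alternative 3 | (2S)-2-[2,4-bis(tert-butyldimethylsilyloxy)phenyl]-8-[(E)-4-(tert-butyldimethylsilyloxy)-3-methylbut-2-enyl]-7-methoxychroman | COc1ccc2c(c1C/C=C(\C)CO[Si](C)(C)C(C)(C)C)O[C@H](c1ccc(O[Si](C)(C)C(C)(C)C)cc1O[Si](C)(C)C(C)(C)C)CC2
A7 | alternative 3 | 2-(hydroxymethyl)-6-[(E)-4-(tert-butyldimethylsilyloxy)-3-methylbut-2-enyl]-5-methoxyphenol | COc1ccc(CO)c(O)c1C/C=C(\C)CO[Si](C)(C)C(C)(C)C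
A8 | alternative 3 | 1-ethenyl-2,4-bis(tert-butyldimethylsilyloxy)benzene | C=Cc1ccc(O[Si](C)(C)C(C)(C)C)cc1O[Si](C)(C)C(C)(C)C
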